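**Retrosynthetic overview** (locants follow the IUPAC name of the target)
1. The vicinal C4(Me)Br/C3HCl pair comes last. It is built from the 4‑methylcyclohex‑3‑enyl oxane via epoxide, then trans‑diaxial chlorohydrin, then tertiary bromide formed with retention through a chloronium ion.
2. The cyclohexene derives from a 2‑methyl‑5‑(oxanyl)cyclohexanone. That ketone derives from a δ‑lactone by excision of one temporary carbonyl carbon (saponification, then hydrodecarboxylation).
3. Key disconnection: cyclohexane bonds C1–C6 and C4–C5 form together in an ester‑tethered intramolecular Diels–Alder reaction. The enabling feature is threefold. The unsubstituted C5H2–C6H2 edge is an ethylene unit. C1, C2, C3 (future CHCl) and C4 (with its CH3) form a 2‑silyloxy‑1,3‑diene. The oxane C3–OH lies along O–C3–C2(oxane)–C1–C6(cyclohexane), one carbonyl carbon short of a six‑membered lactone, so it can carry the ethylene as its acrylate.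
4. Ring order: cyclohexene plus temporary δ‑lactone (step 7), then the oxane by bromoetherification on the lactone template (step 8), then removal of the lactone (step 9).
5. The acyclic precursor comes from three building blocks. 6‑Methylhept‑5‑en‑2‑one supplies all eight oxane carbons. Pent‑1‑yn‑3‑ol supplies cyclohexane C1–C4 and the CH3. Acryloyl chloride supplies C5, C6 and the temporary carbon.

Key step: step 7

Assumption: the sense of induction in step 1 is taken from the known L‑proline → (R) outcome of enamine aminoxylations of aldehydes and cyclic ketones, so D‑proline is chosen for the (S)‑ketol.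

Step 1
Reactants: 1 6-methylhept-5-en-2-one
Product: 3 (3S)-3-hydroxy-6-methylhept-5-en-2-one, via aminoxy ketone 2 (not isolated)
Conditions: PhNO (slow addition), 1 (5 equiv), D‑proline (20 mol %), DMSO, rt; then CuSO4·5H2O (30 mol %), MeOH, 0 °C
Reagents that add atoms: nitrosobenzene O=Nc1ccccc1
Why: Proline‑catalysed enamine α‑aminoxylation, in which the more substituted enamine of the methyl ketone attacks the nitroso oxygen held by the catalyst's carboxylic acid on one enamine face, so that D‑proline should set the (S)‑carbinol centre, after which Cu(II) cleaves the weak N–O bond without touching it.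

Step 2
Reactants: 3 (3S)-3-hydroxy-6-methylhept-5-en-2-one; 4 pent-1-yn-3-ol (racemic)
Product: 5 (6S,7S)-6,10-dimethylundec-9-en-4-yne-3,6,7-triol (C3 epimers)
Conditions: 4 (3 equiv), EtMgBr (6 equiv), THF, 0 → 40 °C; then 3, −40 → 0 °C; aqueous work‑up
Reagents that add atoms: none
Why: Cram‑chelate addition of an alkynyl Grignard reagent, in which the magnesium alkoxide of the ketol locks C=O and C–O in a five‑membered chelate and the acetylide enters from the side of the carbinol H, which sets the (6S) tertiary carbinol, while the C3 centre is a mixture that step 4 erases.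

Step 3
Reactants: 5 (6S,7S)-6,10-dimethylundec-9-en-4-yne-3,6,7-triol
Product: 6 (4E,6S,7S)-6,10-dimethylundeca-4,9-diene-3,6,7-triol (C3 epimers)
Conditions: Red‑Al (6 equiv), THF, 0 °C → rt; aq Rochelle salt
Reagents that add atoms: none
Why: Alkoxide‑directed trans‑hydroalumination of a propargylic alcohol followed by protonolysis should give only the (E)‑alkene and leaves the isolated trisubstituted alkene untouched.

Step 4
Reactants: 6 (4E,6S,7S)-6,10-dimethylundeca-4,9-diene-3,6,7-triol
Product: 7 (4E,6S,7S)-6,7-dihydroxy-6,10-dimethylundeca-4,9-dien-3-one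
Conditions: activated MnO2 (20 equiv), CH2Cl2, rt
Reagents that add atoms: none
Why: MnO2 oxidation is selective for the secondary allylic alcohol over the tertiary allylic and the non‑allylic secondary hydroxyl groups, and both C3 epimers converge on one enone.

Step 5
Reactants: 7 (4E,6S,7S)-6,7-dihydroxy-6,10-dimethylundeca-4,9-dien-3-one; 8 acryloyl chloride
Product: 9 (4E,6S,7S)-6-hydroxy-6,10-dimethyl-3-oxoundeca-4,9-dien-7-yl prop-2-enoate
Conditions: 8 (1.2 equiv), Et3N, CH2Cl2, −40 → 0 °C
Reagents that add atoms: none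
Why: Chemoselective O‑acylation, in which the secondary hydroxyl is esterified while the tertiary one is too hindered at low temperature, places the two‑carbon dienophile on the oxygen that stays in the target.

Step 6
Reactants: 9 (4E,6S,7S)-6-hydroxy-6,10-dimethyl-3-oxoundeca-4,9-dien-7-yl prop-2-enoate
Product: 10 (2Z,4E,6S,7S)-6,10-dimethyl-3,6-bis(trimethylsilyloxy)undeca-2,4,9-trien-7-yl prop-2-enoate
Conditions: TMSOTf (2.6 equiv), Et3N (4 equiv), Et2O, −20 → 0 °C; pentane, cold aq NaHCO3; used crude
Reagents that add atoms: trimethylsilyl triflate C[Si](C)(C)OS(=O)(=O)C(F)(F)F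
Why: Soft enolisation with silyl triflate and amine removes an α′‑proton of the ethyl ketone (the γ‑carbon is quaternary) to give the cross‑conjugated (Z)‑silyl dienol ether with its methyl group "outside", and it caps the tertiary alcohol as a TMS ether.

Step 7
Reactants: 10 (2Z,4E,6S,7S)-6,10-dimethyl-3,6-bis(trimethylsilyloxy)undeca-2,4,9-trien-7-yl prop-2-enoate
Product: 12 (3S,4S,4aS,7S,8aR)-4-hydroxy-4,7-dimethyl-3-(3-methylbut-2-en-1-yl)-3,4,4a,5,8,8a-hexahydro-1H-isochromene-1,6(7H)-dione, via bis-TMS cycloadduct 11 (not isolated)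
Conditions: PhMe (0.01 M), BHT (cat.), 125 °C, sealed tube; then 1 M HCl, THF, 0 °C
Reagents that add atoms: none
Why: On heating, the (1E,3Z)‑2‑silyloxydiene and the acrylate held on the neighbouring carbinol oxygen undergo a concerted, asynchronous normal‑electron‑demand [4+2] cycloaddition in which the acrylate CH2 bonds to the methyl‑bearing diene terminus and the acrylate α‑carbon bonds to the diene terminus next to the quaternary carbinol carbon, so that the "para" preference of the 2‑silyloxy group and the reach of the tether ask for the same regiochemistry. The closest known reaction type is the type 1 ester‑tethered intramolecular Diels–Alder reaction of hexa‑3,5‑dienyl acrylates (1,7,9‑decatriene class), here with a more reactive silyl dienol ether as in intramolecular double Michael reactions. The cyclohexene closes by the cycloaddition itself, and the δ‑lactone closes at the same time as the fused six‑membered ring spanned by the four‑atom tether (C, C, O, C=O). The new ring CH (C4a) is controlled by the two tether stereocentres: in the chair‑like tether the prenyl and methyl groups are equatorial, the methyl group stands anti to the forming bond and the silyloxy group takes the "inside" (axial) position, which exposes one diene face, whereas C8a (endo mode, as drawn) and C7 (diene geometry) are removed or equilibrated in step 9 and need no control. The step needs chemoselectivity for the acrylate over the unactivated prenyl alkene, which electronics secure, an s‑cis diene, which the "outside" methyl group allows, and suppression of acrylate polymerisation, which dilution and BHT secure. The acidic work‑up cleaves both TMS–O bonds and turns the enol ether into the ketone.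

Step 8
Reactants: 12 (3S,4S,4aS,7S,8aR)-4-hydroxy-4,7-dimethyl-3-(3-methylbut-2-en-1-yl)-3,4,4a,5,8,8a-hexahydro-1H-isochromene-1,6(7H)-dione
Product: 13 tricyclic bromo keto lactone (pyrano[3,2-c]isochromene-dione core: 12 with O‑4 bonded to the former alkene CMe2 carbon, giving a cis‑fused 3‑bromo‑2,2‑dimethyloxane with equatorial (S)‑Br)
Conditions: 2,4,4,6‑tetrabromocyclohexa‑2,5‑dienone (1.1 equiv), MeNO2, 0 °C, dark
Reagents that add atoms: 2,4,4,6-tetrabromocyclohexa-2,5-dien-1-one O=C1C(Br)=CC(Br)(Br)C=C1Br
Why: Bromonium‑induced 6‑endo (Markovnikov) bromoetherification, in which the axial tertiary hydroxyl on the chair δ‑lactone attacks the dimethyl‑substituted end of the bromonium ion anti to bromine through a chair fixed by the lactone template, should place the new C–Br bond equatorial (S), while the lactone blocks the secondary oxygen that would otherwise close a tetrahydrofuran.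

Step 9
Reactants: 13 tricyclic bromo keto lactone
Product: 15 (2R,5R)-5-[(2S,3S,5S)-5-bromo-3-hydroxy-2,6,6-trimethyloxan-2-yl]-2-methylcyclohexan-1-one, via lithium carboxylate 14 (not isolated)
Conditions: LiOH (1.1 equiv), THF–H2O, rt, evaporate; then 9‑mesityl‑10‑phenylacridinium BF4 (5 mol %), (PhS)2 (10 mol %), CF3CH2OH–H2O, 450 nm LED, rt
Reagents that add atoms: lithium hydroxide [Li+].[OH-] (its atoms stay only in 14)
Why: Saponification frees the oxane hydroxyl and equilibrates the α‑methyl group to the equatorial position, and photoredox hydrodecarboxylation (carboxylate oxidation, loss of CO2, H transfer from thiophenol to the secondary radical) removes the temporary carbon together with the ring‑fusion stereocentre while ketone, ether and the hindered secondary bromide are not oxidised.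

Step 10
Reactants: 15 (2R,5R)-5-[(2S,3S,5S)-5-bromo-3-hydroxy-2,6,6-trimethyloxan-2-yl]-2-methylcyclohexan-1-one
Product: 16 (2R,5R)-5-[(2S,3S,5S)-5-bromo-2,6,6-trimethyl-3-(triethylsilyloxy)oxan-2-yl]-2-methylcyclohexan-1-one
Conditions: TESOTf (1.3 equiv), 2,6‑lutidine, CH2Cl2, −78 °C
Reagents that add atoms: triethylsilyl triflate CC[Si](CC)(CC)OS(=O)(=O)C(F)(F)F
Why: Silyl triflate silylation covers the hindered axial oxane hydroxyl so that only the cyclohexane oxygen function is dehydrated in step 12.

Step 11
Reactants: 16 (2R,5R)-5-[(2S,3S,5S)-5-bromo-2,6,6-trimethyl-3-(triethylsilyloxy)oxan-2-yl]-2-methylcyclohexan-1-one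
Product: 17 (1S,2R,5R)-5-[(2S,3S,5S)-5-bromo-2,6,6-trimethyl-3-(triethylsilyloxy)oxan-2-yl]-2-methylcyclohexan-1-ol
Conditions: L‑Selectride (1.2 equiv), THF, −78 °C; aqueous work‑up
Reagents that add atoms: none
Why: The bulky trialkylborohydride attacks the 2‑methylcyclohexanone from the equatorial side and should give the axial (1S) alcohol cis to the equatorial methyl group, with its C–O bond antiperiplanar to the tertiary C–H.

Step 12
Reactants: 17 (1S,2R,5R)-5-[(2S,3S,5S)-5-bromo-2,6,6-trimethyl-3-(triethylsilyloxy)oxan-2-yl]-2-methylcyclohexan-1-ol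
Product: 18 (2S,3S,5S)-5-bromo-2,6,6-trimethyl-2-[(1R)-4-methylcyclohex-3-en-1-yl]-3-(triethylsilyloxy)oxane
Conditions: POCl3 (5 equiv), pyridine, 0 → 40 °C
Reagents that add atoms: none
Why: E2 dehydration of the axial dichlorophosphate, which has antiperiplanar axial hydrogens on both sides, should follow the Zaitsev preference known for cis‑2‑methylcyclohexanols and favour the trisubstituted alkene.

Step 13
Reactants: 18 (2S,3S,5S)-5-bromo-2,6,6-trimethyl-2-[(1R)-4-methylcyclohex-3-en-1-yl]-3-(triethylsilyloxy)oxane
Product: 20 (2S,3S,5S)-5-bromo-2,6,6-trimethyl-2-[(1R,3R,6S)-6-methyl-7-oxabicyclo[4.1.0]heptan-3-yl]-3-(triethylsilyloxy)oxane, via bromohydrin 19 (not isolated)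
Conditions: NBS (1.05 equiv), acetone–H2O, 0 °C; then K2CO3, MeOH, rt
Reagents that add atoms: water O; N-bromosuccinimide O=C1CCC(=O)N1Br (its Br stays only in 19)
Why: Bromohydrin formation in which Markovnikov and Fürst–Plattner control coincide only for the bromonium ion trans to the oxanyl group (water attacks the tertiary carbon trans‑diaxially, as with limonene‑type 4‑substituted 1‑methylcyclohexenes), followed by base‑induced SN2 closure, should give the single epoxide whose methyl group is trans to the oxanyl group.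

Step 14
Reactants: 20 (2S,3S,5S)-5-bromo-2,6,6-trimethyl-2-[(1R,3R,6S)-6-methyl-7-oxabicyclo[4.1.0]heptan-3-yl]-3-(triethylsilyloxy)oxane
Product: 21 (1S,2S,4R)-4-[(2S,3S,5S)-5-bromo-2,6,6-trimethyl-3-(triethylsilyloxy)oxan-2-yl]-2-chloro-1-methylcyclohexan-1-ol
Conditions: LiCl (5 equiv), AcOH (3 equiv), THF, rt
Reagents that add atoms: lithium chloride [Li+].[Cl-]
Why: Mildly acid‑assisted SN2 opening of the epoxide by chloride at the secondary carbon is both the less hindered and the trans‑diaxial (Fürst–Plattner) path for this epoxide face and sets the axial (S) C–Cl bond with inversion.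

Step 15
Reactants: 21 (1S,2S,4R)-4-[(2S,3S,5S)-5-bromo-2,6,6-trimethyl-3-(triethylsilyloxy)oxan-2-yl]-2-chloro-1-methylcyclohexan-1-ol
Product: 23 (2S,3S,5S)-5-bromo-2-[(1R,3S,4S)-4-bromo-3-chloro-4-methylcyclohexyl]-2,6,6-trimethyloxan-3-ol, via TES-protected target 22 (not isolated)
Conditions: TMSBr (3 equiv), CH2Cl2, −40 → 0 °C; then HF·pyridine, THF, 0 °C
Reagents that add atoms: bromotrimethylsilane C[Si](C)(C)Br
Why: Conversion of a tertiary alcohol into the bromide with TMSBr, in which the silylated axial oxygen leaves with help from the antiperiplanar axial chlorine and bromide opens the chloronium‑like ion at the tertiary carbon from the face the oxygen left, should give the trans‑diaxial tertiary bromide with retention (S), the low temperature guards against diaxial‑to‑diequatorial halogen interchange, and fluoride then frees the oxane hydroxyl.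

**Compound list**
1 | 6-methylhept-5-en-2-one | CC(=O)CCC=C(C)C | starting material
2 | (3S)-6-methyl-3-[(phenylamino)oxy]hept-5-en-2-one | CC(=O)[C@@H](ONc1ccccc1)CC=C(C)C | intermediate
3 | (3S)-3-hydroxy-6-methylhept-5-en-2-one | CC(=O)[C@@H](O)CC=C(C)C | intermediate
4 | pent-1-yn-3-ol (racemic) | CCC(O)C#C | starting material
5 | (6S,7S)-6,10-dimethylundec-9-en-4-yne-3,6,7-triol (C3 epimers) | O[C@@](C)(C#CC(O)CC)[C@@H](O)CC=C(C)C | intermediate
6 | (4E,6S,7S)-6,10-dimethylundeca-4,9-diene-3,6,7-triol (C3 epimers) | O[C@@](C)(/C=C/C(O)CC)[C@@H](O)CC=C(C)C | intermediate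
7 | (4E,6S,7S)-6,7-dihydroxy-6,10-dimethylundeca-4,9-dien-3-one | O[C@@](C)(/C=C/C(=O)CC)[C@@H](O)CC=C(C)C | intermediate
8 | acryloyl chloride | C=CC(=O)Cl | starting material
9 | (4E,6S,7S)-6-hydroxy-6,10-dimethyl-3-oxoundeca-4,9-dien-7-yl prop-2-enoate | O[C@@](C)(/C=C/C(=O)CC)[C@@H](OC(=O)C=C)CC=C(C)C | intermediate
10 | (2Z,4E,6S,7S)-6,10-dimethyl-3,6-bis(trimethylsilyloxy)undeca-2,4,9-trien-7-yl prop-2-enoate | C[Si](C)(C)O[C@@](C)(/C=C/C(O[Si](C)(C)C)=C/C)[C@@H](OC(=O)C=C)CC=C(C)C | intermediate
11 | (3S,4S,4aS,7S,8aR)-4,7-dimethyl-3-(3-methylbut-2-en-1-yl)-4,6-bis(trimethylsilyloxy)-3,4,4a,7,8,8a-hexahydro-1H-isochromen-1-one (cis‑fused endo adduct) | C[C@@]1(O[Si](C)(C)C)[C@H](CC=C(C)C)OC(=O)[C@@H]2C[C@H](C)C(O[Si](C)(C)C)=C[C@H]12 | intermediate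
12 | (3S,4S,4aS,7S,8aR)-4-hydroxy-4,7-dimethyl-3-(3-methylbut-2-en-1-yl)-3,4,4a,5,8,8a-hexahydro-1H-isochromene-1,6(7H)-dione | C[C@@]1(O)[C@H](CC=C(C)C)OC(=O)[C@@H]2C[C@H](C)C(=O)C[C@H]12 | intermediate
13 | tricyclic bromo keto lactone (12 with O‑4 joined to the former alkene CMe2 carbon; cis‑fused 3‑bromo‑2,2‑dimethyloxane, Br equatorial, S) | CC1(C)O[C@]2(C)[C@H](C[C@@H]1Br)OC(=O)[C@@H]3C[C@H](C)C(=O)C[C@H]23 | intermediate
14 | lithium (1R,2S,5R)-2-[(2S,3S,5S)-5-bromo-3-hydroxy-2,6,6-trimethyloxan-2-yl]-5-methyl-4-oxocyclohexane-1-carboxylate | CC1(C)O[C@@](C)([C@@H]2[C@H](C(=O)[O-])C[C@@H](C)C(=O)C2)[C@@H](O)C[C@@H]1Br.[Li+] | intermediate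
15 | (2R,5R)-5-[(2S,3S,5S)-5-bromo-3-hydroxy-2,6,6-trimethyloxan-2-yl]-2-methylcyclohexan-1-one | CC1(C)O[C@@](C)([C@@H]2CC[C@@H](C)C(=O)C2)[C@@H](O)C[C@@H]1Br | intermediate
16 | (2R,5R)-5-[(2S,3S,5S)-5-bromo-2,6,6-trimethyl-3-(triethylsilyloxy)oxan-2-yl]-2-methylcyclohexan-1-one | CC1(C)O[C@@](C)([C@@H]2CC[C@@H](C)C(=O)C2)[C@@H](O[Si](CC)(CC)CC)C[C@@H]1Br | intermediate
17 | (1S,2R,5R)-5-[(2S,3S,5S)-5-bromo-2,6,6-trimethyl-3-(triethylsilyloxy)oxan-2-yl]-2-methylcyclohexan-1-ol | CC1(C)O[C@@](C)([C@@H]2CC[C@@H](C)[C@@H](O)C2)[C@@H](O[Si](CC)(CC)CC)C[C@@H]1Br | intermediate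
18 | (2S,3S,5S)-5-bromo-2,6,6-trimethyl-2-[(1R)-4-methylcyclohex-3-en-1-yl]-3-(triethylsilyloxy)oxane | CC1(C)O[C@@](C)([C@@H]2CCC(C)=CC2)[C@@H](O[Si](CC)(CC)CC)C[C@@H]1Br | intermediate
19 | (1S,2S,4R)-2-bromo-4-[(2S,3S,5S)-5-bromo-2,6,6-trimethyl-3-(triethylsilyloxy)oxan-2-yl]-1-methylcyclohexan-1-ol | CC1(C)O[C@@](C)([C@@H]2CC[C@](C)(O)[C@@H](Br)C2)[C@@H](O[Si](CC)(CC)CC)C[C@@H]1Br | intermediate
20 | (2S,3S,5S)-5-bromo-2,6,6-trimethyl-2-[(1R,3R,6S)-6-methyl-7-oxabicyclo[4.1.0]heptan-3-yl]-3-(triethylsilyloxy)oxane | CC1(C)O[C@@](C)([C@@H]2CC[C@]3(C)O[C@@H]3C2)[C@@H](O[Si](CC)(CC)CC)C[C@@H]1Br | intermediate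
21 | (1S,2S,4R)-4-[(2S,3S,5S)-5-bromo-2,6,6-trimethyl-3-(triethylsilyloxy)oxan-2-yl]-2-chloro-1-methylcyclohexan-1-ol | CC1(C)O[C@@](C)([C@@H]2CC[C@](C)(O)[C@@H](Cl)C2)[C@@H](O[Si](CC)(CC)CC)C[C@@H]1Br | intermediate
22 | (2S,3S,5S)-5-bromo-2-[(1R,3S,4S)-4-bromo-3-chloro-4-methylcyclohexyl]-2,6,6-trimethyl-3-(triethylsilyloxy)oxane | CC1(C)O[C@@](C)([C@@H]2CC[C@](C)(Br)[C@@H](Cl)C2)[C@@H](O[Si](CC)(CC)CC)C[C@@H]1Br | intermediate
23 | (2S,3S,5S)-5-bromo-2-[(1R,3S,4S)-4-bromo-3-chloro-4-methylcyclohexyl]-2,6,6-trimethyloxan-3-ol | CC1(C)O[C@@](C)([C@@H]2CC[C@](C)(Br)[C@@H](Cl)C2)[C@@H](O)C[C@@H]1Br | target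

Total step count: 15. Longest linear sequence: 15 steps (1 → 23).

**Steps most likely to fail**

Step 15. Ionisation of the β‑chloro tertiary carbinol may be too slow. The cation may also lose a proton, or the two halogens may change places. The fallback sets out from 18 and replaces the stepwise chloronium generation by an interhalogen addition. NBS and Et4NCl in CH2Cl2 at −78 °C add Br and Cl across the ring alkene. The bromonium ion on the face cis to the oxanyl group is opened trans‑diaxially by chloride at the secondary carbon, as in the 5α‑bromo‑6β‑chloro steroid series. This gives 22 directly. The regioisomer that arises from the other bromonium face has to be removed by chromatography. The route is rejoined at 22, which HF·pyridine converts into 23.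

Step 7. The ester tether must adopt its less favoured conformer, so the cycloaddition may be sluggish, may lose to acrylate polymerisation, or may show poor facial selectivity in the flexible acyclic tether.

Step 8. Closure may go 5‑exo to a tetrahydrofuran. The tertiary hydroxyl may translactonise first, and the ketone may be brominated at its α‑carbon. The fallback sets out from 12 and splits C–O and C–Br bond formation into two reactions.
- Reversible, strictly Markovnikov oxymercuration with Hg(OCOCF3)2 in MeNO2 closes the oxane and gives the organomercury trifluoroacetate F1, with mercury equatorial.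
- Aqueous KBr exchanges it to the bromomercurial F2.
- Bromodemercuration with Br2/LiBr in pyridine (ionic conditions, retention) returns the route at 13.

**Further compounds**
F1 | step 8 | analogue of 13 with equatorial Hg(OCOCF3) in place of Br | CC1(C)O[C@]2(C)[C@H](C[C@@H]1[Hg]OC(=O)C(F)(F)F)OC(=O)[C@@H]3C[C@H](C)C(=O)C[C@H]23
F2 | step 8 | analogue of 13 with equatorial HgBr in place of Br | CC1(C)O[C@]2(C)[C@H](C[C@@H]1[Hg]Br)OC(=O)[C@@H]3C[C@H](C)C(=O)C[C@H]23
F0 | step 15 | none | none
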